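The upper chroman is disconnected across C2–C3 and C4–C4a into an aryloxymethyl cation (O1 and C2 on ring A) and an E-stilbene (C3=C4). A catalytic asymmetric oxa-Povarov (4+2) annulation should forge both bonds, close the pyran ring and set the trans C3/C4 stereocentres in one operation. It exploits the 7-oxygen of ring A, para to C4a, which makes C4a the nucleophilic terminus, and the oxygens of the central ring ortho and para to the C4-bearing carbon, which stabilise charge at C4 so that C2 bonds to C3. The precursor is a fully benzylated stilbene carrying the finished (3R)-chroman of the lower half, plus an aryloxymethyl pivalate.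

Key step: step 13

Names used: the upper chroman is numbered O1, C2, C3, C4, C4a–C8a. Ring A is its fused benzene ring, ring B its 3-aryl group, ring C the central benzene ring and ring D the benzene ring of the lower chroman.

Remark on the chemistry: for each chiral catalyst the antipode that gives the stated configuration is taken; the sense of induction has to be established on first use.

Step 1
Reactants: 1 paeonol, 1-(2-hydroxy-4-methoxyphenyl)ethan-1-one
Product: 2 1-(5-bromo-2-hydroxy-4-methoxyphenyl)ethan-1-one
Conditions: NBS (1.05 equiv), MeCN, 0 °C to rt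
Reagents that add atoms: N-bromosuccinimide, O=C1CCC(=O)N1Br
Why: Electrophilic aromatic bromination of an activated phenol should go to C5, which is para to the hydroxyl and ortho to the methoxy group, and not to the crowded position between the two oxygens.

Step 2
Reactants: 2 1-(5-bromo-2-hydroxy-4-methoxyphenyl)ethan-1-one
Product: 3 1-[2-(benzyloxy)-5-bromo-4-methoxyphenyl]ethan-1-one
Conditions: BnBr, K2CO3, DMF, 60 °C
Reagents that add atoms: benzyl bromide, BrCc1ccccc1
Why: Williamson ether synthesis, with heating to break the hydrogen bond between the phenol and the acetyl group; the benzyl ether is removed only in the last step.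

Step 3
Reactants: 3 1-[2-(benzyloxy)-5-bromo-4-methoxyphenyl]ethan-1-one
Product: 5 [2-(benzyloxy)-5-bromo-4-methoxyphenyl]acetic acid, via thiomorpholide 4 (not isolated)
Conditions: S8, morpholine, 130 °C; then NaOH, EtOH/H2O, reflux; then aqueous HCl
Reagents that add atoms: sodium hydroxide, [Na+].[OH-]; water, O
Why: The Willgerodt–Kindler reaction moves the oxidised carbon to the chain end as thioamide 4 (which alone carries the sulfur and the morpholine), and basic hydrolysis of 4 gives the arylacetic acid; aryl bromide and benzyl ether should tolerate both stages.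

Step 4
Reactants: 5 [2-(benzyloxy)-5-bromo-4-methoxyphenyl]acetic acid; 6 4-(benzyloxy)-2-hydroxybenzaldehyde
Product: 7 7-(benzyloxy)-3-[2-(benzyloxy)-5-bromo-4-methoxyphenyl]-2H-chromen-2-one
Conditions: Ac2O, Et3N, 120 °C
Reagents that add atoms: none
Why: Perkin (Oglialoro) condensation: the mixed anhydride of 5 is enolised by Et3N, adds to the aldehyde of 6 and lactonises onto the neighbouring phenol with loss of water to give the 3-arylcoumarin.

Step 5
Reactants: 7 7-(benzyloxy)-3-[2-(benzyloxy)-5-bromo-4-methoxyphenyl]-2H-chromen-2-one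
Product: 8 5-(benzyloxy)-2-[(1Z)-2-[2-(benzyloxy)-5-bromo-4-methoxyphenyl]-3-hydroxyprop-1-en-1-yl]phenol
Conditions: i-Bu2AlH (4 equiv), CH2Cl2, −78 °C to 0 °C; aqueous potassium sodium tartrate
Reagents that add atoms: none
Why: Excess aluminium hydride should reduce the lactone by 1,2-addition through the lactol to the ring-opened allylic alcohol, the Z geometry being inherited from the ring.

Step 6
Reactants: 8 5-(benzyloxy)-2-[(1Z)-2-[2-(benzyloxy)-5-bromo-4-methoxyphenyl]-3-hydroxyprop-1-en-1-yl]phenol
Product: 9 7-(benzyloxy)-3-[2-(benzyloxy)-5-bromo-4-methoxyphenyl]-2H-chromene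
Conditions: PPh3, DIAD, THF, 0 °C to rt
Reagents that add atoms: none
Why: Mitsunobu etherification in which the phenol displaces the activated primary allylic alcohol (6-exo-tet) to close the 2H-chromene without touching the alkene.

Step 7
Reactants: 9 7-(benzyloxy)-3-[2-(benzyloxy)-5-bromo-4-methoxyphenyl]-2H-chromene
Product: 10 (3R)-7-(benzyloxy)-3-[2-(benzyloxy)-5-bromo-4-methoxyphenyl]chromane
Conditions: [Ir(cod)(tBu-PHOX)]BArF (2 mol %), H2 (50 bar), CH2Cl2, rt
Reagents that add atoms: none
Why: Iridium-catalysed asymmetric hydrogenation of a trisubstituted cyclic aryl alkene with a chiral P,N ligand, in which the catalyst differentiates the alkene faces and so sets C3 as R; the homogeneous catalyst should leave aryl bromide and benzyl ethers intact.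

Step 8
Reactants: 11 2,6-dimethoxyphenol
Product: 12 2-(benzyloxy)-1,3-dimethoxybenzene
Conditions: BnBr, K2CO3, DMF, 50 °C
Reagents that add atoms: benzyl bromide, BrCc1ccccc1
Why: Williamson ether synthesis on the hindered but acidic phenol.

Step 9
Reactants: 12 2-(benzyloxy)-1,3-dimethoxybenzene
Product: 13 3-(benzyloxy)-1-bromo-2,4-dimethoxybenzene
Conditions: NBS, MeCN, 0 °C to rt
Reagents that add atoms: N-bromosuccinimide, O=C1CCC(=O)N1Br
Why: Electrophilic bromination of a 1,2,3-trioxygenated benzene should go to C4, which is para to one methoxy group and ortho to the other, and not to the position para to the out-of-plane central benzyloxy group.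

Step 10
Reactants: 13 3-(benzyloxy)-1-bromo-2,4-dimethoxybenzene; 14 potassium vinyltrifluoroborate
Product: 15 3-(benzyloxy)-1-ethenyl-2,4-dimethoxybenzene
Conditions: PdCl2(dppf) (3 mol %), Cs2CO3 (3 equiv), THF/H2O 9:1, 80 °C
Reagents that add atoms: none
Why: Suzuki–Miyaura coupling of the aryl bromide with the vinyltrifluoroborate installs the two carbons that become C3 and C4 of the upper chroman.

Step 11
Reactants: 10 (3R)-7-(benzyloxy)-3-[2-(benzyloxy)-5-bromo-4-methoxyphenyl]chromane; 15 3-(benzyloxy)-1-ethenyl-2,4-dimethoxybenzene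
Product: 16 (3R)-7-(benzyloxy)-3-{2-(benzyloxy)-5-[(E)-2-[3-(benzyloxy)-2,4-dimethoxyphenyl]ethenyl]-4-methoxyphenyl}chromane
Conditions: Pd2(dba)3 (2.5 mol %), P(t-Bu)3·HBF4 (10 mol %), Cy2NMe (1.5 equiv), 1,4-dioxane, 90 °C
Reagents that add atoms: none
Why: Heck reaction in which the arylpalladium bromide from 10 adds to the terminal carbon of styrene 15 and syn β-hydride elimination gives the E-stilbene; the bulky electron-rich phosphine allows oxidative addition into the electron-rich bromide.

Step 12
Reactants: 17 3-(benzyloxy)phenol; 18 chloromethyl pivalate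
Product: 19 [3-(benzyloxy)phenoxy]methyl pivalate
Conditions: Cs2CO3, NaI (10 mol %), DMF, rt
Reagents that add atoms: none
Why: Iodide-assisted SN2 O-alkylation of the phenoxide at the chloromethyl carbon (Williamson type); the hindered pivaloyl carbonyl should resist acyl transfer.

Step 13
Reactants: 16 (3R)-7-(benzyloxy)-3-{2-(benzyloxy)-5-[(E)-2-[3-(benzyloxy)-2,4-dimethoxyphenyl]ethenyl]-4-methoxyphenyl}chromane; 19 [3-(benzyloxy)phenoxy]methyl pivalate
Product: 22 (3R,4S)-7-(benzyloxy)-3-[3-(benzyloxy)-2,4-dimethoxyphenyl]-4-{4-(benzyloxy)-5-[(3R)-7-(benzyloxy)chroman-3-yl]-2-methoxyphenyl}chromane, via aryloxymethyl cation 20 (not isolated), via benzylic cation 21 (not isolated)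
Conditions: chiral IDPi Brønsted acid (N-triflyl imidodiphosphorimidate built from two 3,3′-diaryl-BINOL units, 5 mol %), 19 (1.5 equiv), CHCl3, −40 °C
Reagents that add atoms: none
Why: Proposed new method: the strong chiral acid should ionise pivalate 19 to the aryloxymethyl cation 20, held as an ion pair with the confined chiral anion; the CH2 terminus of 20 adds to the stilbene carbon that bears ring B (C2–C3), the resulting cation 21 at the carbon that bears ring C is captured by the ring A carbon ortho to the ether oxygen and para to the benzyloxy group (C4–C4a), and loss of that ring proton regenerates the acid. The closest known reaction types are the tin tetrachloride-mediated oxa-Povarov reaction of aryl oxocarbenium ions with styrenes and the asymmetric intermolecular Prins reaction of styrenes with formaldehyde under confined chiral Brønsted acids; the asymmetric aryloxymethyl version is not known. The pyran ring closes as a polar (4+2) annulation whose second bond is an intramolecular Friedel–Crafts alkylation forming the six-membered ring (6-endo with respect to the attacking arene C=C). C3 (R) is set by the alkene face that the chiral anion exposes to 20, and C4 (S) follows from C3 because the E geometry is transferred suprafacially or, if 21 lives long enough to rotate, because closure through a chair-like transition state places both aryl groups equatorial (trans). Regioselectivity is needed at the alkene and at ring A: ring C has conjugating alkoxy groups ortho and para to the C4-bearing carbon, whereas on ring B the 2-methoxy group is twisted by its two neighbours and the 3-benzyloxy group is meta, so positive charge should build at C4; closure para to the 7-benzyloxy group should be favoured over the crowded position between the two oxygens.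

Step 14
Reactants: 22 (3R,4S)-7-(benzyloxy)-3-[3-(benzyloxy)-2,4-dimethoxyphenyl]-4-{4-(benzyloxy)-5-[(3R)-7-(benzyloxy)chroman-3-yl]-2-methoxyphenyl}chromane
Product: 23 (3R,4S)-3-(3-hydroxy-2,4-dimethoxyphenyl)-4-{4-hydroxy-5-[(3R)-7-hydroxychroman-3-yl]-2-methoxyphenyl}chroman-7-ol (CNP0202416.1)
Conditions: H2 (1 atm), Pd/C (10 %), EtOAc/MeOH, rt
Reagents that add atoms: none
Why: Hydrogenolysis of the four benzyl aryl ethers over palladium on carbon should free the four phenols; no alkene, halide or other reducible bond remains, and the three stereocentres are not touched.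

Compound list
1 | paeonol, 1-(2-hydroxy-4-methoxyphenyl)ethan-1-one | CC(=O)c1ccc(OC)cc1O | starting material
2 | 1-(5-bromo-2-hydroxy-4-methoxyphenyl)ethan-1-one | CC(=O)c1cc(Br)c(OC)cc1O | intermediate
3 | 1-[2-(benzyloxy)-5-bromo-4-methoxyphenyl]ethan-1-one | CC(=O)c1cc(Br)c(OC)cc1OCc1ccccc1 | intermediate
4 | 2-[2-(benzyloxy)-5-bromo-4-methoxyphenyl]-1-(morpholin-4-yl)ethane-1-thione (thiomorpholide) | S=C(Cc1cc(Br)c(OC)cc1OCc1ccccc1)N1CCOCC1 | intermediate
5 | [2-(benzyloxy)-5-bromo-4-methoxyphenyl]acetic acid | OC(=O)Cc1cc(Br)c(OC)cc1OCc1ccccc1 | intermediate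
6 | 4-(benzyloxy)-2-hydroxybenzaldehyde | O=Cc1ccc(OCc2ccccc2)cc1O | starting material
7 | 7-(benzyloxy)-3-[2-(benzyloxy)-5-bromo-4-methoxyphenyl]-2H-chromen-2-one | O=C1Oc2cc(OCc3ccccc3)ccc2C=C1c1cc(Br)c(OC)cc1OCc1ccccc1 | intermediate
8 | 5-(benzyloxy)-2-[(1Z)-2-[2-(benzyloxy)-5-bromo-4-methoxyphenyl]-3-hydroxyprop-1-en-1-yl]phenol | OC/C(=C\c1ccc(OCc2ccccc2)cc1O)c1cc(Br)c(OC)cc1OCc1ccccc1 | intermediate
9 | 7-(benzyloxy)-3-[2-(benzyloxy)-5-bromo-4-methoxyphenyl]-2H-chromene | COc1cc(OCc2ccccc2)c(C2=Cc3ccc(OCc4ccccc4)cc3OC2)cc1Br | intermediate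
10 | (3R)-7-(benzyloxy)-3-[2-(benzyloxy)-5-bromo-4-methoxyphenyl]chromane | COc1cc(OCc2ccccc2)c([C@@H]2COc3cc(OCc4ccccc4)ccc3C2)cc1Br | intermediate
11 | 2,6-dimethoxyphenol | COc1cccc(OC)c1O | starting material
12 | 2-(benzyloxy)-1,3-dimethoxybenzene | COc1cccc(OC)c1OCc1ccccc1 | intermediate
13 | 3-(benzyloxy)-1-bromo-2,4-dimethoxybenzene | COc1ccc(Br)c(OC)c1OCc1ccccc1 | intermediate
14 | potassium vinyltrifluoroborate | [K+].C=C[B-](F)(F)F | starting material
15 | 3-(benzyloxy)-1-ethenyl-2,4-dimethoxybenzene | C=Cc1ccc(OC)c(OCc2ccccc2)c1OC | intermediate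
16 | (3R)-7-(benzyloxy)-3-{2-(benzyloxy)-5-[(E)-2-[3-(benzyloxy)-2,4-dimethoxyphenyl]ethenyl]-4-methoxyphenyl}chromane | COc1cc(OCc2ccccc2)c([C@@H]2COc3cc(OCc4ccccc4)ccc3C2)cc1/C=C/c1ccc(OC)c(OCc2ccccc2)c1OC | intermediate
17 | 3-(benzyloxy)phenol | Oc1cccc(OCc2ccccc2)c1 | starting material
18 | chloromethyl pivalate (chloromethyl 2,2-dimethylpropanoate) | CC(C)(C)C(=O)OCCl | starting material
19 | [3-(benzyloxy)phenoxy]methyl pivalate | CC(C)(C)C(=O)OCOc1cccc(OCc2ccccc2)c1 | intermediate
20 | aryloxymethyl cation, [3-(benzyloxy)phenyl](methylidene)oxonium | C=[O+]c1cccc(OCc2ccccc2)c1 | intermediate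
21 | benzylic cation after C2–C3 bonding: cation at the carbon bearing ring C, next to the (R)-carbon that bears ring B and the CH2–O–aryl arm | COc1cc(OCc2ccccc2)c([C@@H]2COc3cc(OCc4ccccc4)ccc3C2)cc1[CH+][C@@H](COc1cccc(OCc2ccccc2)c1)c1ccc(OC)c(OCc2ccccc2)c1OC | intermediate
22 | (3R,4S)-7-(benzyloxy)-3-[3-(benzyloxy)-2,4-dimethoxyphenyl]-4-{4-(benzyloxy)-5-[(3R)-7-(benzyloxy)chroman-3-yl]-2-methoxyphenyl}chromane | COc1cc(OCc2ccccc2)c([C@@H]2COc3cc(OCc4ccccc4)ccc3C2)cc1[C@@H]1c2ccc(OCc3ccccc3)cc2OC[C@H]1c1ccc(OC)c(OCc2ccccc2)c1OC | intermediate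
23 | (3R,4S)-3-(3-hydroxy-2,4-dimethoxyphenyl)-4-{4-hydroxy-5-[(3R)-7-hydroxychroman-3-yl]-2-methoxyphenyl}chroman-7-ol | COc1cc(O)c([C@@H]2COc3cc(O)ccc3C2)cc1[C@@H]1c2ccc(O)cc2OC[C@H]1c1ccc(OC)c(O)c1OC | target

Total step count: 14. Longest linear sequence: 10 steps (steps 1–7, 11, 13 and 14).

Steps most likely to fail

Step 13 (proposed new method). The chiral acid may discriminate the two faces of so large a stilbene poorly. The acid may also protonate the electron-rich alkene and start oligomerisation, and cation 20 may alkylate other activated rings. The fallback uses known chemistry and builds the same pyran ring through O1–C2 and C3–C4; it sets out from 10, 6 and 15 and comes back at 22. Bromide 10 would undergo bromine–lithium exchange (n-BuLi, THF, −78 °C), and the aryllithium would add to the lithium phenoxide of aldehyde 6 to give the ortho-hydroxybenzhydrol F1. Styrene 15 would be oxidised in the anti-Markovnikov sense (Wacker-type, PdCl2(MeCN)2, 1,4-benzoquinone, t-BuOH/H2O) to the arylacetaldehyde F2. With a diarylprolinol silyl ether and a carboxylic acid co-catalyst, F1 should lose water to its ortho-quinone methide and the enamine of F2 should add to it. This known amine-catalysed (4+2) annulation should give the trans-chroman-2-ol F3, with catalyst control at C3 and trans placement of the aryl group at C4. Et3SiH/BF3·OEt2 would then remove the anomeric hydroxyl and return 22.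

Step 7. The ortho-benzyloxy group twists ring C out of the alkene plane, so hydrogenation may be slow and the faces poorly differentiated. The fallback sets out from 8 (step 6 is then skipped) and comes back at 10. Hydroxyl-directed asymmetric hydrogenation of allylic alcohol 8 with Ru(OAc)2(BINAP), H2 and MeOH should give the saturated diol F4. Mitsunobu closure of its phenol onto the primary alcohol (PPh3, DIAD, THF) leaves the stereocentre untouched and returns 10.

Step 11. Oxidative addition into the hindered, electron-rich bromide may be slow, and insertion may occur with the opposite regiochemistry or be followed by double-bond isomerisation. The fallback sets out from 15 and comes back at 16. Cross-metathesis of 15 with vinylboronic acid pinacol ester (second-generation Grubbs catalyst, RuCl2(H2IMes)(PCy3)(=CHPh), CH2Cl2, 40 °C) should give the (E)-styrylboronate F5. Suzuki–Miyaura coupling of F5 with bromide 10 (PdCl2(dppf), K2CO3, dioxane/H2O, 80 °C) then delivers 16 with fixed regiochemistry and E geometry.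

Further compounds
F1 | step 13 | [4-(benzyloxy)-2-hydroxyphenyl]{4-(benzyloxy)-5-[(3R)-7-(benzyloxy)chroman-3-yl]-2-methoxyphenyl}methanol (both carbinol epimers) | COc1cc(OCc2ccccc2)c([C@@H]2COc3cc(OCc4ccccc4)ccc3C2)cc1C(O)c1ccc(OCc2ccccc2)cc1O
F2 | step 13 | [3-(benzyloxy)-2,4-dimethoxyphenyl]acetaldehyde | O=CCc1ccc(OC)c(OCc2ccccc2)c1OC
F3 | step 13 | (3R,4S)-7-(benzyloxy)-3-[3-(benzyloxy)-2,4-dimethoxyphenyl]-4-{4-(benzyloxy)-5-[(3R)-7-(benzyloxy)chroman-3-yl]-2-methoxyphenyl}chroman-2-ol (both anomers) | COc1cc(OCc2ccccc2)c([C@@H]2COc3cc(OCc4ccccc4)ccc3C2)cc1[C@@H]1c2ccc(OCc3ccccc3)cc2OC(O)[C@H]1c1ccc(OC)c(OCc2ccccc2)c1OC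
F4 | step 7 | 5-(benzyloxy)-2-{(2R)-2-[2-(benzyloxy)-5-bromo-4-methoxyphenyl]-3-hydroxypropyl}phenol | OC[C@H](Cc1ccc(OCc2ccccc2)cc1O)c1cc(Br)c(OC)cc1OCc1ccccc1
F5 | step 11 | 2-{(E)-2-[3-(benzyloxy)-2,4-dimethoxyphenyl]ethenyl}-4,4,5,5-tetramethyl-1,3,2-dioxaborolane | COc1ccc(/C=C/B2OC(C)(C)C(C)(C)O2)c(OC)c1OCc1ccccc1
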